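Thursday's run opened the meeting: at 120 min, the time allowed for this flask, it held 21.7% X where Tuesday's held 9.1%.

| flask | E | G | remark | time |
|---|---|---|---|---|
| Thursday's | 0.034 M | 1.2 mM | run made earlier |  |
| Tuesday's | 0.075 M | 1.2 mM | run made earlier |  |
| flask | 0.050 M | 1.2 mM |  | 2.0 h |

| run | time / min | X / % | E / % |
|---|---|---|---|
| Thursday's | 30.0 | 3.1 | 88.8 |
| Thursday's | 40.0 | 4.5 | 85.0 |
| Thursday's | 60.0 | 9.1 | 78.8 |
| Thursday's | 80.0 | 13.3 | 73.8 |
| Thursday's | 120 | 21.7 | 63.0 |
| Tuesday's | 30.0 | 1.9 | 94.7 |
| Tuesday's | 40.0 | 1.6 | 92.5 |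
| Tuesday's | 60.0 | 4.2 | 91.2 |
| Tuesday's | 80.0 | 6.2 | 88.4 |
| Tuesday's | 120 | 9.1 | 82.9 |

(each reading ± 0.5 percentage points)

1. the moment within 2.0 h at which there is most X
2. the amount of X, in percent of the E charged, at that time

- given per volume of solution although it is solid: E
- at the start none of E is in solution

The chair asked which number could be carried to the new charge. As minute-taker, I argued that the share should not be frozen, but the share times the E charge: in the readings at 120 min, with the same G in both runs, that product differs between the runs by a factor of 1.08, while the charges differ by 2.21, so at this G and time X looks zero order in the solid charged. Taking the mean of that product over both runs, as a share of this flask's charge, I got 14.2%, and this is the charge-blind output. I added that X was still rising in the last interval of both runs, from 13.3% to 21.7% on Thursday's and from 6.2% to 9.1% on Tuesday's, so I put the maximum at the end.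

The forecast was then read: 14.4% (13.3% to 15.5%) at 2 h (1.9 h to 2 h), on the ground that “X depends on dissolved monomer, not on the charge”. Its share stood 0.2 percentage points above mine.

The flask gave 14.9% at 2.00 h.

    2 J → D (k = 3.30 × 10⁸ /M/s)
    E ⇌ L, rate k2*(cs2 - [L]) while solid is left; crystals form when [L] > cs2 (solubility = 15.0 mM, k = 0.00950 /min)
    G → 2 Q (k = 0.00560 /min)
    L + J → X + J, rate k4*[J]*[L] (k = 16000 /M/s)
    2 L → Z (k = 0.0640 /M/min)
    L + Q → J + X (k = 4.30 × 10⁵ /M/s)

That is 0.70 points above the charge-blind output of 14.2%. The neighbour flask keeps this E charge but holds 3.0 × 10⁻⁴ M of G, a quarter of the flask's charge. Scaled by the square root of the ratio of G, the output is 7.10%. The neighbour flask gave 8.61% X. At 2.00 h its J stood at 6.58 × 10⁻⁹ M against 1.32 × 10⁻⁸ M in the flask, half as much, and its L stood at 14.2% against 10.6%.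

(The earlier runs and the new flask are calculated on assumed constants; noise was put on by code.)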